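**Plan**

- Retrosynthesis: the 5‑O‑methyl and two O‑benzyl bonds are put back first (target ⇒ fully etherified flavone). Then C4–C4a of ring C is cut (⇒ β‑aryloxy‑α‑methoxycinnamic acid), then the vinyl ether bond O1–C2 (⇒ tetramethoxyphenol + enol tosylate), then C2–C3 (⇒ benzoate + methoxyacetate).
- Enabling feature: in the 2,3,4,5‑tetramethoxyphenyl ether the only ring‑A carbon still bearing hydrogen is the future C4a. It is flanked by the ether oxygen O1 and the 5‑methoxyl and lies para to the 7‑methoxyl, so acylation can only occur there.
- Forward: rings A and B are bought. The C2–C3–C4 chain is built on ring B by a crossed Claisen condensation and joined to ring A through O1 by vinylic substitution. Ring C, the only ring made, then closes by Friedel–Crafts acylation at C4–C4a.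
- Stereochemistry: the target has no stereocentre. The only stereo‑element on the way is the E alkene (carboxyl cis to aryloxy), set by chelate‑controlled enol tosylation and carried through a retentive substitution.
- End game: one Lewis‑acid step removes the chelated 5‑methyl ether and both benzyl ethers.

Key step: step 7

Remark: the target contains no stereocentre and no stereogenic double bond; it is achiral, so the structure given is a single compound and no enantiocontrol is needed.
Remark: enolates, phenoxides and carboxylates that are only the deprotonated forms of numbered compounds, and the aryloxyboron species hydrolysed in the work‑up of step 8, are treated as forms of those compounds and carry no number.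

**Route**

Step 1
Reactants: 1 1,2,3,4-tetramethoxybenzene
Product: 4 2,3,4,5-tetramethoxyphenol, via (2,3,4,5-tetramethoxyphenyl)lithium 2 (not isolated), via lithium trimethoxy(2,3,4,5-tetramethoxyphenyl)borate 3 (not isolated)
Conditions: n‑BuLi, TMEDA, THF, 0 °C; B(OMe)3, −78 °C → rt; AcOH, 30% aq. H2O2, 0 °C → rt
Reagents that add atoms: hydrogen peroxide, OO
Why: Directed ortho‑metalation at the only kind of ring C–H (next to a methoxyl), borylation and oxidative C–B to C–O exchange (lithiation–borylation–oxidation) should give the phenol, whose single open position then sits beside the new hydroxyl; the weakly acidic oxidation is chosen to spare the electron‑rich phenol from quinone formation.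

Step 2
Reactants: 5 methyl 3,5-dihydroxy-4-methoxybenzoate
Product: 6 methyl 3,5-bis(benzyloxy)-4-methoxybenzoate
Conditions: BnBr, K2CO3, DMF, 60 °C
Reagents that add atoms: benzyl bromide, BrCc1ccccc1
Why: Williamson etherification of both phenols should proceed cleanly under carbonate conditions that leave the methyl ester intact.

Step 3
Reactants: 6 methyl 3,5-bis(benzyloxy)-4-methoxybenzoate; 7 methyl methoxyacetate
Product: 8 methyl 3-[3,5-bis(benzyloxy)-4-methoxyphenyl]-2-methoxy-3-oxopropanoate (racemic at C2)
Conditions: 7 (2.2 equiv), LDA (2.2 equiv), THF, −78 °C; then 6, −78 → 0 °C; 1 M HCl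
Reagents that add atoms: none
Why: In this crossed Claisen condensation the methoxyacetate is fully converted to its lithium enolate, so no neutral enolisable ester remains for self‑condensation, the non‑enolisable benzoate is the only acyl acceptor, and the product is drained as its stabilised enolate; the C2 stereocentre is formed racemic and is erased in step 4.

Step 4
Reactants: 8 methyl 3-[3,5-bis(benzyloxy)-4-methoxyphenyl]-2-methoxy-3-oxopropanoate
Product: 9 methyl (E)-3-[3,5-bis(benzyloxy)-4-methoxyphenyl]-2-methoxy-3-(tosyloxy)prop-2-enoate (tosyloxy cis to the ester)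
Conditions: LiHMDS, THF, −78 °C; Ts2O, −78 °C → rt
Reagents that add atoms: p‑toluenesulfonic anhydride, Cc1ccc(cc1)S(=O)(=O)OS(=O)(=O)c1ccc(C)cc1
Why: O‑sulfonylation of the lithium enolate, held U‑shaped by chelation of lithium between the ketone and ester oxygens, should place the tosyloxy group cis to the ester (stereodefined enol tosylate formation), and the anhydride avoids the α‑chlorination that sulfonyl chlorides can cause.

Step 5
Reactants: 9 methyl (E)-3-[3,5-bis(benzyloxy)-4-methoxyphenyl]-2-methoxy-3-(tosyloxy)prop-2-enoate; 4 2,3,4,5-tetramethoxyphenol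
Product: 10 methyl (E)-3-[3,5-bis(benzyloxy)-4-methoxyphenyl]-2-methoxy-3-(2,3,4,5-tetramethoxyphenoxy)prop-2-enoate
Conditions: 4 (1.2 equiv), Cs2CO3, DMF, 60 °C, argon
Reagents that add atoms: none
Why: Nucleophilic vinylic substitution (addition–elimination) of the cesium phenoxide at the β‑carbon, which is activated by both the ester and the sulfonyloxy group, should expel tosylate with retention, as in the classical phenoxide/β‑chlorocinnamate ether synthesis, leaving the aryloxy group cis to the ester.

Step 6
Reactants: 10 methyl (E)-3-[3,5-bis(benzyloxy)-4-methoxyphenyl]-2-methoxy-3-(2,3,4,5-tetramethoxyphenoxy)prop-2-enoate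
Product: 11 (E)-3-[3,5-bis(benzyloxy)-4-methoxyphenyl]-2-methoxy-3-(2,3,4,5-tetramethoxyphenoxy)prop-2-enoic acid
Conditions: LiOH·H2O, THF/MeOH/H2O, 40 °C; then 1 M HCl to pH 3, 0 °C
Reagents that add atoms: lithium hydroxide, [Li+].[OH-]
Why: Saponification of the methyl ester (acyl–oxygen cleavage by hydroxide) should leave the benzyl ethers and the base‑stable enol ether untouched, and the brief cold acidification only liberates the acid.

Step 7
Reactants: 11 (E)-3-[3,5-bis(benzyloxy)-4-methoxyphenyl]-2-methoxy-3-(2,3,4,5-tetramethoxyphenoxy)prop-2-enoic acid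
Product: 13 2-[3,5-bis(benzyloxy)-4-methoxyphenyl]-3,5,6,7,8-pentamethoxy-4H-chromen-4-one, via mixed trifluoroacetic anhydride 12 (not isolated)
Conditions: TFAA (3 equiv), CH2Cl2, 0 °C → rt
Reagents that add atoms: none
Why: TFAA converts the acid into mixed anhydride 12, whose acyl carbon (or the donor‑stabilised acylium ion formed by loss of trifluoroacetate) is attacked by C6 of the tetramethoxyphenoxy ring, and loss of the proton restores ring A and gives the 4‑pyranone. The closest known reactions are the Ruhemann‑type cyclodehydration of β‑aryloxycinnamic acids to flavones and the TFAA‑mediated closure of 2‑aryloxybenzoic acids to xanthones. Ring C closes as a six‑membered ring by 6‑exo‑trig attack at the acyl carbon, forming C4–C4a; no stereocentre is created. The step needs closure onto ring A and not onto the also activated ring B (which would give an indenone). This is secured by the E geometry, which holds the acyl group cis to the aryloxy group and trans to ring B, and by the preference for six‑ over five‑membered closure. On ring A only one carbon carries hydrogen, and it is activated by the ortho ether oxygen, the ortho 5‑methoxyl and the para 7‑methoxyl, so no regioisomer can form. The activation is mild enough that the benzyl and methyl ethers should survive.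

Step 8
Reactants: 13 2-[3,5-bis(benzyloxy)-4-methoxyphenyl]-3,5,6,7,8-pentamethoxy-4H-chromen-4-one
Product: 14 5,3',5'-trihydroxy-3,6,7,8,4'-pentamethoxyflavone
Conditions: BCl3 (6 equiv), pentamethylbenzene, CH2Cl2, −78 → 0 °C; then H2O
Reagents that add atoms: none
Why: Lewis‑acid ether cleavage with boron trichloride should remove both benzyl ethers at low temperature (the benzyl cations being captured by pentamethylbenzene) and, on warming, the 5‑methyl ether alone among the methyl ethers, because only it forms a six‑membered boron chelate with the C4 carbonyl (chelation‑directed peri‑demethylation).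

**Compound list**

1 | 1,2,3,4-tetramethoxybenzene | COc1ccc(OC)c(OC)c1OC | starting material
2 | (2,3,4,5-tetramethoxyphenyl)lithium | [Li]c1cc(OC)c(OC)c(OC)c1OC | intermediate (not isolated)
3 | lithium trimethoxy(2,3,4,5-tetramethoxyphenyl)borate | [Li+].CO[B-](OC)(OC)c1cc(OC)c(OC)c(OC)c1OC | intermediate (not isolated)
4 | 2,3,4,5-tetramethoxyphenol | Oc1cc(OC)c(OC)c(OC)c1OC | intermediate
5 | methyl 3,5-dihydroxy-4-methoxybenzoate | COC(=O)c1cc(O)c(OC)c(O)c1 | starting material
6 | methyl 3,5-bis(benzyloxy)-4-methoxybenzoate | COC(=O)c1cc(OCc2ccccc2)c(OC)c(OCc2ccccc2)c1 | intermediate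
7 | methyl methoxyacetate | COCC(=O)OC | starting material
8 | methyl 3-[3,5-bis(benzyloxy)-4-methoxyphenyl]-2-methoxy-3-oxopropanoate (racemic) | COC(=O)C(OC)C(=O)c1cc(OCc2ccccc2)c(OC)c(OCc2ccccc2)c1 | intermediate
9 | methyl (E)-3-[3,5-bis(benzyloxy)-4-methoxyphenyl]-2-methoxy-3-(tosyloxy)prop-2-enoate | COC(=O)/C(OC)=C(\OS(=O)(=O)c1ccc(C)cc1)c1cc(OCc2ccccc2)c(OC)c(OCc2ccccc2)c1 | intermediate
10 | methyl (E)-3-[3,5-bis(benzyloxy)-4-methoxyphenyl]-2-methoxy-3-(2,3,4,5-tetramethoxyphenoxy)prop-2-enoate | COC(=O)/C(OC)=C(\Oc1cc(OC)c(OC)c(OC)c1OC)c1cc(OCc2ccccc2)c(OC)c(OCc2ccccc2)c1 | intermediate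
11 | (E)-3-[3,5-bis(benzyloxy)-4-methoxyphenyl]-2-methoxy-3-(2,3,4,5-tetramethoxyphenoxy)prop-2-enoic acid | OC(=O)/C(OC)=C(\Oc1cc(OC)c(OC)c(OC)c1OC)c1cc(OCc2ccccc2)c(OC)c(OCc2ccccc2)c1 | intermediate
12 | (E)-3-[3,5-bis(benzyloxy)-4-methoxyphenyl]-2-methoxy-3-(2,3,4,5-tetramethoxyphenoxy)prop-2-enoic trifluoroacetic anhydride | O=C(OC(=O)C(F)(F)F)/C(OC)=C(\Oc1cc(OC)c(OC)c(OC)c1OC)c1cc(OCc2ccccc2)c(OC)c(OCc2ccccc2)c1 | intermediate (not isolated)
13 | 2-[3,5-bis(benzyloxy)-4-methoxyphenyl]-3,5,6,7,8-pentamethoxy-4H-chromen-4-one | COc1c(-c2cc(OCc3ccccc3)c(OC)c(OCc3ccccc3)c2)oc2c(OC)c(OC)c(OC)c(OC)c2c1=O | intermediate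
14 | 5,3',5'-trihydroxy-3,6,7,8,4'-pentamethoxyflavone | COc1c(O)cc(-c2oc3c(OC)c(OC)c(OC)c(O)c3c(=O)c2OC)cc1O | target

**Count**

Total steps: 8. Longest linear sequence: 7 steps (5 → 14, steps 2–8).

**Steps most likely to fail**

1. Step 5. The phenoxide may attack the sulfur of the enol tosylate (sulfonyl transfer back to the keto ester) faster than the crowded, tetrasubstituted vinylic carbon, or the alkene geometry may be partly lost in a long‑lived carbanion. Fallback, setting out from 8: Vilsmeier‑type chlorodehydroxylation of the enol with oxalyl chloride and DMF in CH2Cl2 should give methyl 3-[3,5-bis(benzyloxy)-4-methoxyphenyl]-3-chloro-2-methoxyprop-2-enoate F1, a vinylogous acid chloride with no sulfonyl centre to intercept the nucleophile. Displacement of chloride by the cesium salt of 4 in DMF, the classical β‑chlorocinnamate route to β‑aryloxycinnamates, then returns to the route at 10; an isomer mixture would be separated or equilibrated at that stage.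

2. Step 7. The mixed anhydride of this donor‑substituted acrylic acid may be too weak an electrophile to close the ring, or the acid released may cleave the enol ether before closure. Fallback, setting out from 4 and keeping the same C4–C4a bond but forming it with reversed polarity: bromination of 4 with NBS in MeCN at 0 °C at its only free position should give 2-bromo-3,4,5,6-tetramethoxyphenol F2. Vinylic substitution on 9 (Cs2CO3, DMF) would give methyl (E)-3-[3,5-bis(benzyloxy)-4-methoxyphenyl]-3-(2-bromo-3,4,5,6-tetramethoxyphenoxy)-2-methoxyprop-2-enoate F3. Bromine–lithium exchange with n‑BuLi in THF at −100 °C, followed by intramolecular acylation of the aryllithium by the methyl ester (Parham cyclisation), closes ring C and returns to the route at 13.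

3. Step 8. Dealkylation may go too far (loss of the 3‑, 4'‑ or 6‑O‑methyl once neighbouring oxygens carry boron), or the benzyl cations may alkylate the electron‑rich rings. Fallback, setting out from 13, separating the two deprotections: hydrogenolysis (H2, Pd/C, EtOAc/MeOH), which generates no cations and touches no methyl ether, should give 2-(3,5-dihydroxy-4-methoxyphenyl)-3,5,6,7,8-pentamethoxy-4H-chromen-4-one F4. Protic, hydrogen‑bond‑assisted cleavage of the peri 5‑methyl ether alone (conc. HCl in AcOH, 80 °C) then returns to the route at 14.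

**Further compounds**

F1 | step 5 | methyl 3-[3,5-bis(benzyloxy)-4-methoxyphenyl]-3-chloro-2-methoxyprop-2-enoate (alkene geometry not controlled) | COC(=O)C(OC)=C(Cl)c1cc(OCc2ccccc2)c(OC)c(OCc2ccccc2)c1
F2 | step 7 | 2-bromo-3,4,5,6-tetramethoxyphenol | Oc1c(Br)c(OC)c(OC)c(OC)c1OC
F3 | step 7 | methyl (E)-3-[3,5-bis(benzyloxy)-4-methoxyphenyl]-3-(2-bromo-3,4,5,6-tetramethoxyphenoxy)-2-methoxyprop-2-enoate | COC(=O)/C(OC)=C(\Oc1c(Br)c(OC)c(OC)c(OC)c1OC)c1cc(OCc2ccccc2)c(OC)c(OCc2ccccc2)c1
F4 | step 8 | 2-(3,5-dihydroxy-4-methoxyphenyl)-3,5,6,7,8-pentamethoxy-4H-chromen-4-one | COc1c(O)cc(-c2oc3c(OC)c(OC)c(OC)c(OC)c3c(=O)c2OC)cc1O
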